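**Plan**
- Cuts: first the C(sp)–C(sp2) bond between alkyne carbon C5' and alkene carbon C6' of the side-chain enyne, which gives the dioxane alkyne acid 18 and the (E)-iodoalkene 22. Then, in 18, the C3–O2 bond of the 1,2-dioxane (hydroperoxy ketal plus secondary mesylate) and the C6(OMe)(OO) unit back to a 1,1-disubstituted alkene. Last, the two allylic C–C bonds of the acyclic chain (epoxide 4, linchpin 6, silylbutynyl bromide 5).
- Forward: two Grignard couplings build the C11 chain; ozonolysis in methanol and a 6-exo-tet peroxide alkylation close the only ring (O1–O2–C3–C4–C5–C6); the side-chain alcohol is oxidised to the acid; the enyne bond is made last.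
- Stereochemistry: C3 comes from ethyl (S)-4-chloro-3-hydroxybutanoate, is carried as the (R)-carbinol and is inverted once in the peroxide SN2. C6 is set by acid equilibration in methanol (axial OMe, both carbon chains equatorial). The E alkene comes from a Takai olefination and is retained in the coupling.
- Enabling feature: the terminal sp C–H of the pent-4-ynyl arm on C6, three CH2 groups away from the ring, faces an sp2 C–I on the keto chain. The O1–O2 bond is a hindered dialkyl peroxyketal without O–H, so the union can be run on the unprotected acid and ketone.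

Key step: step 13

Remark: the ring is numbered O1, O2, C3 (CH2CO2H carbon, S), C4, C5, C6 (peroxyketal carbon, R). In the target OMe and CH2CO2H are cis, so in the chair OMe is axial and both carbon chains are equatorial. Compounds 1, 5, 6 and 19 are taken as catalogue compounds.

**Route**

Step 1
Reactants: 1 ethyl (3S)-4-chloro-3-hydroxybutanoate
Product: 2 (3S)-4-chlorobutane-1,3-diol
Conditions: NaBH4 (2 equiv), EtOH, 0 °C to rt; aq. NH4Cl work-up
Reagents that add atoms: none
Why: Hydroxyl-assisted NaBH4 reduction of a β-hydroxy ester should give the 1,3-diol without touching the C–Cl bond or the chiral-pool stereocentre.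

Step 2
Reactants: 2 (3S)-4-chlorobutane-1,3-diol
Product: 3 (2S)-4-[(tert-butyldimethylsilyl)oxy]-1-chlorobutan-2-ol
Conditions: TBSCl (1.05 equiv), imidazole (2 equiv), CH2Cl2, −20 to 0 °C
Reagents that add atoms: tert-butyldimethylsilyl chloride, CC(C)(C)[Si](C)(C)Cl
Why: Selective monosilylation; the bulky silyl chloride should react at the primary hydroxyl well before the secondary one.

Step 3
Reactants: 3 (2S)-4-[(tert-butyldimethylsilyl)oxy]-1-chlorobutan-2-ol
Product: 4 tert-butyldimethyl{2-[(2S)-oxiran-2-yl]ethoxy}silane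
Conditions: K2CO3 (2 equiv), MeOH, 0 °C to rt
Reagents that add atoms: none
Why: Intramolecular Williamson (3-exo-tet) closure of the chlorohydrin; the C–O bond at the stereocentre is not broken, so the S configuration is kept.

Step 4
Reactants: 5 (4-bromobut-1-yn-1-yl)trimethylsilane; 6 3-chloro-2-(chloromethyl)prop-1-ene
Product: 8 [6-(chloromethyl)hept-6-en-1-yn-1-yl]trimethylsilane, via butynylmagnesium bromide 7 (not isolated)
Conditions: 5, Mg, THF, rt; then added to 6 (3 equiv), Li2CuCl4 (3 mol%), THF, −20 to 0 °C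
Reagents that add atoms: none
Why: Copper-catalysed allylic substitution of a Grignard reagent on the symmetrical bis-allylic dichloride, in which SN2 and SN2' attack give the same product; excess 6 should suppress double substitution, and the silyl cap masks the acidic alkyne C–H.

Step 5
Reactants: 8 [6-(chloromethyl)hept-6-en-1-yn-1-yl]trimethylsilane; 4 tert-butyldimethyl{2-[(2S)-oxiran-2-yl]ethoxy}silane
Product: 10 (3R)-1-[(tert-butyldimethylsilyl)oxy]-6-methylidene-11-(trimethylsilyl)undec-10-yn-3-ol, via allylmagnesium chloride 9 (not isolated)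
Conditions: 8, Mg, THF, 0 °C (slow addition); then 4, CuI (10 mol%), THF, −30 to 0 °C; aq. NH4Cl
Reagents that add atoms: none
Why: Copper-catalysed opening of a terminal epoxide by a 2-substituted allyl Grignard reagent at the unsubstituted carbon, both allyl termini being equivalent; the stereocentre is untouched and becomes R only through the change in CIP priorities.

Step 6
Reactants: 10 (3R)-1-[(tert-butyldimethylsilyl)oxy]-6-methylidene-11-(trimethylsilyl)undec-10-yn-3-ol
Product: 11 (3R)-1-[(tert-butyldimethylsilyl)oxy]-6-methylidene-11-(trimethylsilyl)undec-10-yn-3-yl methanesulfonate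
Conditions: MsCl (1.3 equiv), Et3N (2 equiv), CH2Cl2, 0 °C
Reagents that add atoms: methanesulfonyl chloride, CS(=O)(=O)Cl
Why: Standard O-sulfonylation with retention, which turns the carbinol into the leaving group for the ring closure.

Step 7
Reactants: 11 (3R)-1-[(tert-butyldimethylsilyl)oxy]-6-methylidene-11-(trimethylsilyl)undec-10-yn-3-yl methanesulfonate
Product: 13 (3R)-1-[(tert-butyldimethylsilyl)oxy]-6-hydroperoxy-6-methoxy-11-(trimethylsilyl)undec-10-yn-3-yl methanesulfonate (both C6 epimers), via carbonyl oxide 12 (not isolated)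
Conditions: O3 (1.0 equiv, Sudan Red 7B end point), CH2Cl2/MeOH (4:1), −78 °C; N2 purge
Reagents that add atoms: ozone, [O-][O+]=O; methanol, CO
Why: Criegee ozonolysis of the 1,1-disubstituted alkene gives the ketone oxide and formaldehyde, and methanol traps the ketone oxide as the α-methoxy hydroperoxide; the electron-rich alkene should react far faster than the silyl-capped alkyne, and the new C6 centre forms without control (corrected in step 9).

Step 8
Reactants: 13 (3R)-1-[(tert-butyldimethylsilyl)oxy]-6-hydroperoxy-6-methoxy-11-(trimethylsilyl)undec-10-yn-3-yl methanesulfonate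
Product: 14 tert-butyl{2-[(3S)-6-methoxy-6-[5-(trimethylsilyl)pent-4-yn-1-yl]-1,2-dioxan-3-yl]ethoxy}dimethylsilane (both C6 epimers)
Conditions: KOtBu (1.1 equiv), 18-crown-6 (1.1 equiv), toluene, 0 °C
Reagents that add atoms: none
Why: Intramolecular alkylation of the hydroperoxy ketal anion (a weakly basic α-effect nucleophile) by the secondary mesylate, a 6-exo-tet SN2 closure that should invert C3 cleanly from R to S.

Step 9
Reactants: 14 tert-butyl{2-[(3S)-6-methoxy-6-[5-(trimethylsilyl)pent-4-yn-1-yl]-1,2-dioxan-3-yl]ethoxy}dimethylsilane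
Product: 16 2-[(3S,6R)-6-methoxy-6-(pent-4-yn-1-yl)-1,2-dioxan-3-yl]ethan-1-ol, via C-silylated alcohol 15 (not isolated)
Conditions: CSA (0.2 equiv), MeOH, rt; then K2CO3 (2 equiv), rt; chromatography
Reagents that add atoms: methanol, CO
Why: Acid-catalysed transketalisation through the peroxycarbenium ion should equilibrate C6 to the epimer with axial OMe (anomeric effect) and both carbon chains equatorial, which is 6R, so both epimers of 14 converge; the same acidic methanol cleaves the primary TBS ether and K2CO3/MeOH then removes the alkynyl silyl group.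

Step 10
Reactants: 16 2-[(3S,6R)-6-methoxy-6-(pent-4-yn-1-yl)-1,2-dioxan-3-yl]ethan-1-ol
Product: 18 2-[(3S,6R)-6-methoxy-6-(pent-4-yn-1-yl)-1,2-dioxan-3-yl]acetic acid, via aldehyde 17 (not isolated)
Conditions: TEMPO (0.2 equiv), PhI(OAc)2 (2.5 equiv), MeCN/H2O (1:1), rt
Reagents that add atoms: water, O
Why: Oxoammonium (TEMPO/PhI(OAc)2) oxidation of the primary alcohol through the aldehyde hydrate to the acid; the oxidising, base-free medium should leave the peroxide and the alkyne alone and give no chance for β-elimination of the peroxide from the aldehyde.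

Step 11
Reactants: 19 undec-10-en-2-one
Product: 21 9-oxodecanal, via ozonide 20 (not isolated)
Conditions: O3, CH2Cl2, −78 °C; then PPh3 (1.2 equiv), −78 °C to rt
Reagents that add atoms: ozone, [O-][O+]=O
Why: Ozonolysis of the terminal alkene with reductive work-up should give the keto aldehyde one carbon shorter.

Step 12
Reactants: 21 9-oxodecanal
Product: 22 (10E)-11-iodoundec-10-en-2-one
Conditions: CrCl2 (6 equiv), CHI3 (2 equiv), dioxane/THF (6:1), 0 °C to rt
Reagents that add atoms: iodoform, IC(I)I
Why: Takai olefination; the geminal dichromium species from CHI3 and CrCl2 adds to the aldehyde much faster than to the ketone, and elimination from the adduct should give the E-iodoalkene.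

Step 13
Reactants: 18 2-[(3S,6R)-6-methoxy-6-(pent-4-yn-1-yl)-1,2-dioxan-3-yl]acetic acid; 22 (10E)-11-iodoundec-10-en-2-one
Product: 23 2-[(3S,6R)-6-methoxy-6-[(6E)-15-oxohexadec-6-en-4-yn-1-yl]-1,2-dioxan-3-yl]acetic acid
Conditions: Pd(PPh3)4 (5 mol%), CuI (10 mol%), i-Pr2NH (5 equiv), 22 (1.2 equiv), THF, rt, degassed; aq. NaH2PO4 work-up
Reagents that add atoms: none
Why: Sonogashira coupling: zerovalent palladium inserts into the sp2 C–I bond of 22 with retention of the E geometry, CuI and the amine turn the terminal C–H of the pentynyl arm of 18 into a copper acetylide that transmetalates to palladium, and reductive elimination forms the C(sp)–C(sp2) bond of the enyne. The closest known reaction type is the palladium/copper alkynylation of alkenyl iodides with terminal alkynes that carry a 1,2-dioxane. No ring is closed and no stereocentre is formed; C3, C6 and the alkene geometry are carried through unchanged. The step needs chemoselectivity for the C–I bond over the O1–O2 bond and the carbonyl groups: the peroxide is a dialkyl peroxyketal without O–H next to a fully substituted carbon and should react only slowly with PPh3 or zerovalent palladium at room temperature, whereas alkenyl iodides undergo oxidative addition quickly. The acid is present as its ammonium carboxylate, which cannot enolise toward β-elimination of the peroxide, and the methyl ketone is inert, so the coupling should deliver the complete unprotected target.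

**Compound list**

1 | ethyl (3S)-4-chloro-3-hydroxybutanoate | CCOC(=O)C[C@H](O)CCl | starting material
2 | (3S)-4-chlorobutane-1,3-diol | OCC[C@H](O)CCl | intermediate
3 | (2S)-4-[(tert-butyldimethylsilyl)oxy]-1-chlorobutan-2-ol | CC(C)(C)[Si](C)(C)OCC[C@H](O)CCl | intermediate
4 | tert-butyldimethyl{2-[(2S)-oxiran-2-yl]ethoxy}silane | CC(C)(C)[Si](C)(C)OCC[C@H]1CO1 | intermediate
5 | (4-bromobut-1-yn-1-yl)trimethylsilane | C[Si](C)(C)C#CCCBr | starting material
6 | 3-chloro-2-(chloromethyl)prop-1-ene | C=C(CCl)CCl | starting material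
7 | [4-(trimethylsilyl)but-3-yn-1-yl]magnesium bromide | C[Si](C)(C)C#CCC[Mg]Br | intermediate
8 | [6-(chloromethyl)hept-6-en-1-yn-1-yl]trimethylsilane | C[Si](C)(C)C#CCCCC(=C)CCl | intermediate
9 | [2-methylidene-7-(trimethylsilyl)hept-6-yn-1-yl]magnesium chloride | C[Si](C)(C)C#CCCCC(=C)C[Mg]Cl | intermediate
10 | (3R)-1-[(tert-butyldimethylsilyl)oxy]-6-methylidene-11-(trimethylsilyl)undec-10-yn-3-ol | C[Si](C)(C)C#CCCCC(=C)CC[C@@H](O)CCO[Si](C)(C)C(C)(C)C | intermediate
11 | (3R)-1-[(tert-butyldimethylsilyl)oxy]-6-methylidene-11-(trimethylsilyl)undec-10-yn-3-yl methanesulfonate | C[Si](C)(C)C#CCCCC(=C)CC[C@@H](OS(C)(=O)=O)CCO[Si](C)(C)C(C)(C)C | intermediate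
12 | carbonyl oxide (ketone O-oxide at C6) of 11 after loss of formaldehyde | C[Si](C)(C)C#CCCCC(=[O+][O-])CC[C@@H](OS(C)(=O)=O)CCO[Si](C)(C)C(C)(C)C | intermediate
13 | (3R)-1-[(tert-butyldimethylsilyl)oxy]-6-hydroperoxy-6-methoxy-11-(trimethylsilyl)undec-10-yn-3-yl methanesulfonate (both C6 epimers) | C[Si](C)(C)C#CCCCC(OC)(OO)CC[C@@H](OS(C)(=O)=O)CCO[Si](C)(C)C(C)(C)C | intermediate
14 | tert-butyl{2-[(3S)-6-methoxy-6-[5-(trimethylsilyl)pent-4-yn-1-yl]-1,2-dioxan-3-yl]ethoxy}dimethylsilane (both C6 epimers) | COC1(CCCC#C[Si](C)(C)C)CC[C@@H](CCO[Si](C)(C)C(C)(C)C)OO1 | intermediate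
15 | 2-[(3S,6R)-6-methoxy-6-[5-(trimethylsilyl)pent-4-yn-1-yl]-1,2-dioxan-3-yl]ethan-1-ol | CO[C@@]1(CCCC#C[Si](C)(C)C)CC[C@@H](CCO)OO1 | intermediate
16 | 2-[(3S,6R)-6-methoxy-6-(pent-4-yn-1-yl)-1,2-dioxan-3-yl]ethan-1-ol | CO[C@@]1(CCCC#C)CC[C@@H](CCO)OO1 | intermediate
17 | 2-[(3S,6R)-6-methoxy-6-(pent-4-yn-1-yl)-1,2-dioxan-3-yl]acetaldehyde | CO[C@@]1(CCCC#C)CC[C@@H](CC=O)OO1 | intermediate
18 | 2-[(3S,6R)-6-methoxy-6-(pent-4-yn-1-yl)-1,2-dioxan-3-yl]acetic acid | CO[C@@]1(CCCC#C)CC[C@@H](CC(=O)O)OO1 | intermediate
19 | undec-10-en-2-one | CC(=O)CCCCCCCC=C | starting material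
20 | 9-(1,2,4-trioxolan-3-yl)nonan-2-one | CC(=O)CCCCCCCC1OCOO1 | intermediate
21 | 9-oxodecanal | CC(=O)CCCCCCCC=O | intermediate
22 | (10E)-11-iodoundec-10-en-2-one | CC(=O)CCCCCCC/C=C/I | intermediate
23 | 2-[(3S,6R)-6-methoxy-6-[(6E)-15-oxohexadec-6-en-4-yn-1-yl]-1,2-dioxan-3-yl]acetic acid | CO[C@@]1(CCCC#C/C=C/CCCCCCCC(C)=O)CC[C@@H](CC(=O)O)OO1 | target

**Step count and risks**

Total steps: 13. Longest linear sequence: 10 (steps 1, 2, 3, 5, 6, 7, 8, 9, 10, 13).

Steps most likely to fail:

1. Step 13. The carboxylate may tie up CuI or palladium and stall the coupling, and a stalled coupling would leave room for Glaser-type dimerisation of the alkyne and for slow reductive cleavage of the O–O bond by PPh3. Fallback: the union is moved one oxidation level back. It sets out from 16, which is coupled with 22 under the same Pd(PPh3)4/CuI/i-Pr2NH conditions to give 2-[(3S,6R)-6-methoxy-6-[(6E)-15-oxohexadec-6-en-4-yn-1-yl]-1,2-dioxan-3-yl]ethan-1-ol F1. The TEMPO/PhI(OAc)2 oxidation in MeCN/H2O is then run last on F1 and comes back to the route at 23.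

2. Step 8. E2 elimination of the mesylate or base-induced Kornblum–DeLaMare fragmentation of the peroxide may outrun the 6-exo displacement. Fallback: the ring is closed under acid by opening an oxetane instead of displacing a sulfonate under base. It sets out from 10.
   - TBAF in THF removes both silyl groups and should give (3R)-6-methylideneundec-10-yne-1,3-diol F2.
   - TsCl/pyridine at 0 °C should sulfonylate the primary hydroxyl to give (3R)-3-hydroxy-6-methylideneundec-10-yn-1-yl 4-methylbenzenesulfonate F3.
   - KOtBu in THF closes (2R)-2-(3-methylideneoct-7-yn-1-yl)oxetane F4 without touching the stereocentre.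
   - Ozonolysis in CH2Cl2/MeOH at −78 °C gives (2R)-2-(3-hydroperoxy-3-methoxyoct-7-yn-1-yl)oxetane F5.
   - Catalytic BF3·OEt2 in CH2Cl2 at −78 to 0 °C should promote 6-exo attack of the hydroperoxide on the oxetane C2 with inversion, giving 2-[(3S)-6-methoxy-6-(pent-4-yn-1-yl)-1,2-dioxan-3-yl]ethan-1-ol as a mixture of C6 epimers F6.
   - CSA in MeOH equilibrates F6 at C6 and comes back to the route at 16.

3. Step 12. Elimination from the chromium adduct may not be fully E-selective, and the Z-iodide would be carried into the enyne. Fallback: the iodoalkene is made by syn hydrometalation of an alkyne. It sets out from 21.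
   - Dimethyl (1-diazo-2-oxopropyl)phosphonate with K2CO3 in MeOH (Ohira–Bestmann, aldehyde-selective) should give undec-10-yn-2-one F7.
   - Ethylene glycol with catalytic TsOH in refluxing toluene gives 2-methyl-2-(non-8-yn-1-yl)-1,3-dioxolane F8.
   - Cp2Zr(H)Cl in THF followed by I2 gives 2-[(8E)-9-iodonon-8-en-1-yl]-2-methyl-1,3-dioxolane F9 as the E isomer only.
   - PPTS in acetone/H2O removes the ketal and comes back to the route at 22.

**Further compounds**

F1 | step 13 | 2-[(3S,6R)-6-methoxy-6-[(6E)-15-oxohexadec-6-en-4-yn-1-yl]-1,2-dioxan-3-yl]ethan-1-ol | CO[C@@]1(CCCC#C/C=C/CCCCCCCC(C)=O)CC[C@@H](CCO)OO1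
F2 | step 8 | (3R)-6-methylideneundec-10-yne-1,3-diol | C#CCCCC(=C)CC[C@@H](O)CCO
F3 | step 8 | (3R)-3-hydroxy-6-methylideneundec-10-yn-1-yl 4-methylbenzenesulfonate | C#CCCCC(=C)CC[C@@H](O)CCOS(=O)(=O)c1ccc(C)cc1
F4 | step 8 | (2R)-2-(3-methylideneoct-7-yn-1-yl)oxetane | C#CCCCC(=C)CC[C@@H]1CCO1
F5 | step 8 | (2R)-2-(3-hydroperoxy-3-methoxyoct-7-yn-1-yl)oxetane (both epimers at the ketal carbon) | C#CCCCC(OC)(OO)CC[C@@H]1CCO1
F6 | step 8 | 2-[(3S)-6-methoxy-6-(pent-4-yn-1-yl)-1,2-dioxan-3-yl]ethan-1-ol (both C6 epimers) | COC1(CCCC#C)CC[C@@H](CCO)OO1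
F7 | step 12 | undec-10-yn-2-one | CC(=O)CCCCCCCC#C
F8 | step 12 | 2-methyl-2-(non-8-yn-1-yl)-1,3-dioxolane | CC1(CCCCCCCC#C)OCCO1
F9 | step 12 | 2-[(8E)-9-iodonon-8-en-1-yl]-2-methyl-1,3-dioxolane | CC1(CCCCCCC/C=C/I)OCCO1
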